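**Retrosynthetic overview**
- Feature: in each benzo ring the lactone oxygen O1 (on C8a), the C8 methoxyl and the C7 hydroxyl sit on three neighbouring carbons, which is the pattern of 2-methoxyresorcinol. Both pyranone rings are therefore cut at C4–C4a and at O1–C2, leaving two molecules of that arene and two α-formyl ester units (C2/C3/C4), one on cyclohexene C2 and one on the β-carbon of the vinyl arm at C1.
- The bis(α-formyl) diester comes from a diester by twofold Claisen formylation. Its but-3-enoate arm comes from the C1 aldehyde by Takai iodo-olefination and palladium-catalysed Reformatsky coupling.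
- The cyclohexene with its C1 quaternary and C2 tertiary stereocentres comes from an endo-selective catalytic asymmetric Diels–Alder reaction of methacrolein with ethyl (3E)-5-methylhexa-3,5-dienoate, made from prenal by olefination and deconjugation.
- Ring order: the carbocycle first (step 3), then both pyranone rings together in the last step (step 7); the benzo rings are bought.

Key step: step 7

Assumption: the (S)-configured oxazaborolidinium catalyst in step 3 is assigned from the usual pre-transition-state model for 2-substituted acroleins; if the facial sense proves to be the reverse, the enantiomeric catalyst from (R)-diphenylprolinol is used with no other change.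

**Step 1**
Reactants: 1 3-methylbut-2-enal (prenal); 2 triethyl phosphonoacetate
Product: 3 ethyl (2E)-5-methylhexa-2,4-dienoate
Conditions: NaH, THF, 0 °C → rt
Reagents that add atoms: none
Why: Horner–Wadsworth–Emmons olefination of an unhindered enal with a stabilised phosphonate anion, which should give the (2E)-dienoate through the thermodynamically controlled elimination.

**Step 2**
Reactants: 3 ethyl (2E)-5-methylhexa-2,4-dienoate
Product: 5 ethyl (3E)-5-methylhexa-3,5-dienoate, via lithium trienolate 4 (not isolated)
Conditions: LiN(i-Pr)2, THF–DMPU, −78 °C; then AcOH, −78 °C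
Reagents that add atoms: none
Why: Deconjugative isomerisation by kinetic α-protonation of an extended enolate: ε-deprotonation of a terminal methyl group of the s-trans dienoate gives the trienolate, and protonation at the α-carbon should leave the terminal 2-methyl-1,3-diene with the new C3=C4 bond E.

**Step 3**
Reactants: 5 ethyl (3E)-5-methylhexa-3,5-dienoate; 6 methacrolein
Product: 7 ethyl 2-[(1R,6S)-6-formyl-3,6-dimethylcyclohex-2-en-1-yl]acetate (CHO cis to the CH2CO2Et arm)
Conditions: (S)-tetrahydro-1-(2-methylphenyl)-3,3-diphenyl-1H,3H-pyrrolo[1,2-c][1,3,2]oxazaborole (20 mol %), (CF3SO2)2NH (18 mol %), CH2Cl2, −78 → −40 °C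
Reagents that add atoms: none
Why: Catalytic asymmetric Diels–Alder reaction, a [4+2] cycloaddition that keeps every atom of 5 and 6, in which the C1-alkyl and C3-methyl groups of diene 5 both direct its CH2 terminus to the β-carbon of boron-bound 6 (quaternary carbon next to the CH2CO2Et-bearing carbon, ring methyl para to it), the endo position of the formyl group expected for an acyclic diene under Lewis acid activation places CHO cis to the CH2CO2Et arm, and shielding of one face of the s-trans enal by a catalyst phenyl group should direct the diene to the Re face at Cα, setting the (1R,6S) pair in one event.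

**Step 4**
Reactants: 7 ethyl 2-[(1R,6S)-6-formyl-3,6-dimethylcyclohex-2-en-1-yl]acetate
Product: 8 ethyl 2-[(1R,6S)-6-[(E)-2-iodoethenyl]-3,6-dimethylcyclohex-2-en-1-yl]acetate
Conditions: CrCl2 (6 equiv), CHI3 (2 equiv), THF, 0 °C → rt
Reagents that add atoms: iodoform, IC(I)I
Why: Takai olefination, in which the geminal dichromium species from CHI3 and divalent chromium adds to the aldehyde only (the ester is inert) and eliminates to the (E)-iodoalkene, an outcome reinforced by the adjacent quaternary carbon, which also has no α-hydrogen to epimerise.

**Step 5**
Reactants: 8 ethyl 2-[(1R,6S)-6-[(E)-2-iodoethenyl]-3,6-dimethylcyclohex-2-en-1-yl]acetate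
Product: 9 ethyl (3E)-4-[(1R,2R)-2-(2-ethoxy-2-oxoethyl)-1,4-dimethylcyclohex-3-en-1-yl]but-3-enoate
Conditions: BrZnCH2CO2Et (from BrCH2CO2Et, Zn dust, Me3SiCl activation, THF), Pd(PPh3)4 (5 mol %), THF–DMPU, 50 °C
Reagents that add atoms: ethyl 2-(bromozincio)acetate, CCOC(=O)C[Zn]Br
Why: Negishi-type cross-coupling of a Reformatsky reagent, prepared in the flask from ethyl bromoacetate by zinc insertion, with an alkenyl iodide (oxidative addition to zerovalent palladium, transmetalation from zinc, reductive elimination), which should retain the E geometry and tolerate the ester, and any β,γ to α,β isomer formed would converge in step 6 through the same dienolate.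

**Step 6**
Reactants: 9 ethyl (3E)-4-[(1R,2R)-2-(2-ethoxy-2-oxoethyl)-1,4-dimethylcyclohex-3-en-1-yl]but-3-enoate
Product: 11 bis(α-formyl) diester of the cyclohexene core (compound 9 carrying a formyl group on each ester α-carbon; epimers at those carbons in equilibrium with enol forms; ring stereocentres unchanged; used crude), via disodium bis(enolate) 10 (not isolated)
Conditions: NaH (excess), HCO2Et (excess), EtOH (cat.), THF, 0 °C → rt; then cold 1 M HCl
Reagents that add atoms: ethyl formate, CCOC=O
Why: Twofold crossed Claisen condensation (α-formylation) in which the arm reacts as a dienolate at its α-carbon and the ring-arm ester as a simple enolate, both condensations being driven by formation of the stabilised sodium enolates of the formyl esters, while the C1 and C2 ring stereocentres carry no acidic hydrogen.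

**Step 7**
Reactants: 11 bis(α-formyl) diester; 12 2-methoxybenzene-1,3-diol (2.2 equiv, two molecules are incorporated)
Product: 13 CNP0264408.1, 7-hydroxy-3-[(E)-2-[(1R,2R)-2-(7-hydroxy-8-methoxy-2-oxo-2H-chromen-3-yl)-1,4-dimethylcyclohex-3-en-1-yl]ethenyl]-8-methoxy-2H-chromen-2-one
Conditions: CF3CO2H–CH2Cl2 (1:4), 0 °C → rt
Reagents that add atoms: none
Why: Proposed new method: the closest known reaction type is the Pechmann condensation of resorcinols with α-formyl alkyl- and arylacetates to 3-substituted 7-hydroxycoumarins, but it has not been shown twofold on one substrate or on an α-alkenyl α-formyl ester (the 2-(hydroxymethylene)but-3-enoate arm), whose dienol should behave alike because acid protonates it kinetically at the α-carbon to give the same O-protonated aldehyde. Each protonated formyl carbon should alkylate 12 at an arene carbon ortho to one hydroxyl and para to the other (the two such carbons are mirror-related, so only the 7-hydroxy-8-methoxy pattern can arise), forming the C4–C4a bond. Loss of water through the para-hydroxybenzyl cation and attack of the ortho hydroxyl on the ester carbonyl with loss of ethanol then form the O1–C2 bond, so each pyranone ring closes by 6-exo-trig lactonisation, the acid equilibrating E and Z cinnamate isomers until the Z isomer is drained. No stereocentre is formed: the two epimeric formyl-bearing carbons become the sp2 C3 atoms, the C1 and C2 ring stereocentres carry no acidic hydrogen, and the arm alkene should stay E and in place because C1 is quaternary and the alkene ends up conjugated with the coumarin. The step needs chemoselectivity for the two formyl groups over the trisubstituted C3=C4 ring alkene and for lactonisation over a second arylation of the benzylic cation; the high nucleophilicity of the trioxygenated arene should let dilute CF3CO2H at or below ambient temperature suffice, which should protonate the ring alkene only slowly, and only a slight excess of 12 is used.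

**Compound list**
1 | 3-methylbut-2-enal (prenal) | CC(C)=CC=O | starting material
2 | triethyl phosphonoacetate | CCOC(=O)CP(=O)(OCC)OCC | starting material
3 | ethyl (2E)-5-methylhexa-2,4-dienoate | CCOC(=O)/C=C/C=C(C)C | intermediate
4 | lithium trienolate of 3 (lithium 1-ethoxy-5-methylhexa-1,3,5-trien-1-olate, 3E) | C=C(C)/C=C/C=C([O-])OCC.[Li+] | intermediate
5 | ethyl (3E)-5-methylhexa-3,5-dienoate | CCOC(=O)C/C=C/C(C)=C | intermediate
6 | methacrolein | C=C(C)C=O | starting material
7 | ethyl 2-[(1R,6S)-6-formyl-3,6-dimethylcyclohex-2-en-1-yl]acetate | O=C[C@@]1(C)CCC(C)=C[C@H]1CC(=O)OCC | intermediate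
8 | ethyl 2-[(1R,6S)-6-[(E)-2-iodoethenyl]-3,6-dimethylcyclohex-2-en-1-yl]acetate | I/C=C/[C@@]1(C)CCC(C)=C[C@H]1CC(=O)OCC | intermediate
9 | ethyl (3E)-4-[(1R,2R)-2-(2-ethoxy-2-oxoethyl)-1,4-dimethylcyclohex-3-en-1-yl]but-3-enoate | CCOC(=O)C/C=C/[C@@]1(C)CCC(C)=C[C@H]1CC(=O)OCC | intermediate
10 | disodium bis(enolate) of the bis(α-formyl) diester | CCOC(=O)C(=C[O-])/C=C/[C@@]1(C)CCC(C)=C[C@H]1C(=C[O-])C(=O)OCC.[Na+].[Na+] | intermediate
11 | bis(α-formyl) diester of the cyclohexene core (epimeric at both formyl-bearing carbons, in equilibrium with its enol forms) | CCOC(=O)C(C=O)/C=C/[C@@]1(C)CCC(C)=C[C@H]1C(C=O)C(=O)OCC | intermediate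
12 | 2-methoxybenzene-1,3-diol (2-methoxyresorcinol) | COc1c(O)cccc1O | starting material
13 | CNP0264408.1 | COc1c(O)ccc2cc(/C=C/[C@@]3(C)CCC(C)=C[C@H]3c3cc4ccc(O)c(OC)c4oc3=O)c(=O)oc12 | target

**Totals**
Total step count: 7. Longest linear sequence: 7 steps (from prenal 1 to 13).

**Steps most likely to fail**

1. Step 7 (proposed new method). What may go wrong: acid-induced migration or hydroarylation of the ring alkene, γ-protonation of the dienol arm that diverts it into conjugate addition or 2H-chromene formation, capture of the benzylic cation by a second arene before lactonisation, or lactonisation stopping at one ring.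
Fallback (known chemistry: aldol addition, then acid-mediated deprotection, lactonisation and dehydration), setting out from 9 and 12 and coming back at 13. Arene 12 is protected with MeOCH2Cl and i-Pr2NEt in CH2Cl2 as 1,3-bis(methoxymethoxy)-2-methoxybenzene F1. F1 is lithiated ortho to an acetal oxygen (n-BuLi, TMEDA, THF, 0 °C) and quenched with DMF to give 2,4-bis(methoxymethoxy)-3-methoxybenzaldehyde F2. Diester 9 is deprotonated at both α-carbons with LiN(i-Pr)2 (THF, −78 °C), and the two enolates, the arm reacting as a dienolate at its α-carbon, add to two molecules of F2 to give the bis(β-hydroxy ester) F3 as a diastereomer mixture. p-TsOH in MeOH at 40 °C then removes the four methoxymethyl groups, the freed ortho phenols lactonise and the benzylic hydroxyls are eliminated, which should give 13 under acid far weaker than that of the condensation.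

2. Step 3. What may go wrong: poor endo/exo discrimination with the α-methyl dienophile, insufficient facial selectivity, or slow turnover because the ester of the diene competes for the boron centre.
Fallback, setting out from 5 and 6 and coming back at 7. The cycloaddition is run without chiral control (EtAlCl2, CH2Cl2, −78 °C), which should give the racemic cis aldehyde F4 with the same regio- and endo selectivity. F4 is condensed with (1R,2R)-N,N'-dimethyl-1,2-diphenylethane-1,2-diamine (Et2O, 4 Å molecular sieves) to give two diastereomeric imidazolidines, the aminal of the (1R,6S) aldehyde F5 and the aminal of the (1S,6R) aldehyde F6, which are separated by chromatography. F5 is hydrolysed with dilute aqueous HCl in Et2O to release 7 and the recoverable diamine.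

3. Step 6. What may go wrong: incomplete formylation at the hindered ring-arm ester next to the quaternary carbon, competing Claisen self-condensation, and loss of the formylating agent by base-induced decarbonylation.
Fallback, setting out from 9 and coming back at 11. Diester 9 is heated with tert-butoxybis(dimethylamino)methane, t-BuOCH(NMe2)2, neat or in toluene at 100–120 °C. This aminomethylenation proceeds through the ester enolate and formamidinium ion pair without strong base and should give the bis(dimethylaminomethylene) diester F7. Brief hydrolysis of the two enamines with 1 M HCl in THF at 0 °C then gives 11.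

**Further compounds**
F1 | step 7 | 1,3-bis(methoxymethoxy)-2-methoxybenzene | COCOc1cccc(OCOC)c1OC
F2 | step 7 | 2,4-bis(methoxymethoxy)-3-methoxybenzaldehyde | COCOc1ccc(C=O)c(OCOC)c1OC
F3 | step 7 | bis(β-hydroxy ester) from 9 and two molecules of F2 (diastereomer mixture) | CCOC(=O)C(C(O)c1ccc(OCOC)c(OC)c1OCOC)/C=C/[C@@]1(C)CCC(C)=C[C@H]1C(C(O)c1ccc(OCOC)c(OC)c1OCOC)C(=O)OCC
F4 | step 3 | racemic cis ethyl 2-(6-formyl-3,6-dimethylcyclohex-2-en-1-yl)acetate (both enantiomers) | O=C[C@@]1(C)CCC(C)=C[C@H]1CC(=O)OCC.O=C[C@]1(C)CCC(C)=C[C@@H]1CC(=O)OCC
F5 | step 3 | (4R,5R)-1,3-dimethyl-4,5-diphenylimidazolidine aminal of 7 | CN1[C@H](c2ccccc2)[C@@H](c2ccccc2)N(C)C1[C@@]1(C)CCC(C)=C[C@H]1CC(=O)OCC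
F6 | step 3 | (4R,5R)-1,3-dimethyl-4,5-diphenylimidazolidine aminal of the (1S,6R) enantiomer of 7 | CN1[C@H](c2ccccc2)[C@@H](c2ccccc2)N(C)C1[C@]1(C)CCC(C)=C[C@@H]1CC(=O)OCC
F7 | step 6 | bis(dimethylaminomethylene) diester from 9 | CCOC(=O)C(=CN(C)C)/C=C/[C@@]1(C)CCC(C)=C[C@H]1C(=CN(C)C)C(=O)OCC
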